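**Assumption:** the SMILES decodes to the all-trans guaiacin core (tetralin C1 = S, C2 = S, C3 = R; aryl/Me/Me trans,trans). Its 4'-O carries an erythro side chain (carbinol C7'' = S, O-bearing C8'' = R). Ring A is the fused arene, ring B the pendant arene and ring C the side-chain arene.

## Retrosynthetic overview
1. 15 ⇐ ketone 14 by chelate-controlled hydride reduction plus ester cleavage. 14 ⇐ Weinreb amide 13 + aryl-Mg from 3, so ring C is attached last and no phenol/C6C3 etherification of guaiacin is used.
2. 13 ⇐ acyclic dibenzylbutane 12 by oxidative benzylic C–H/aryl C–H closure (C1–C8a). This key step forms the only ring made in the synthesis (step 7 of 9); all three arenes are bought.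
3. 12 ⇐ (E,E)-diene 11 by one double asymmetric hydrogenation that sets both methyl stereocentres.
4. 11 ⇐ 2,3-dimethylbutadiene + two different aryl halides (3, 10) by two Heck arylations.
5. 10 ⇐ 4-bromoguaiacol + ethyl L-lactate, where Mitsunobu inversion fixes C8''.

## Route

**Step 1**
Reactants: 1, 4-iodo-2-methoxyphenol; 2, pivaloyl chloride
Product: 3, 4-iodo-2-methoxyphenyl pivalate
Conditions: Et3N, DMAP (cat.), CH2Cl2, 0 °C → rt
Reagents that add atoms: pivaloyl chloride (2), CC(C)(C)C(=O)Cl
Why: DMAP-catalysed O-acylation; the hindered, electron-withdrawing ester tolerates Pd and low-temperature Grignard chemistry and later switches rings A and C off toward DDQ.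

**Step 2**
Reactants: 3, 4-iodo-2-methoxyphenyl pivalate; 4, 2,3-dimethylbuta-1,3-diene
Product: 5, 4-[(1E)-2,3-dimethylbuta-1,3-dien-1-yl]-2-methoxyphenyl pivalate
Conditions: 4 (6 equiv), Pd(OAc)2 (3 mol %), P(o-tol)3 (9 mol %), Et3N, BHT, MeCN, 80 °C, sealed tube
Reagents that add atoms: 2,3-dimethylbuta-1,3-diene (4), C=C(C)C(C)=C
Why: Mizoroki–Heck arylation of a 1,3-diene at the terminal CH2; the π-allyl-Pd intermediate loses the benzylic H to give the conjugated (E)-aryl diene, and excess diene suppresses a second arylation.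

**Step 3**
Reactants: 6, 4-bromo-2-methoxyphenol; 7, ethyl (S)-lactate
Product: 8, ethyl (2R)-2-(4-bromo-2-methoxyphenoxy)propanoate
Conditions: PPh3, DIAD, THF, 0 °C → rt
Reagents that add atoms: ethyl (S)-lactate (7), CCOC(=O)[C@H](C)O
Why: Mitsunobu etherification; clean SN2 inversion of the lactate carbinol (S → R) sets C8''.

**Step 4**
Reactants: 8, ethyl (2R)-2-(4-bromo-2-methoxyphenoxy)propanoate; 9, N,O-dimethylhydroxylamine hydrochloride
Product: 10, (2R)-2-(4-bromo-2-methoxyphenoxy)-N-methoxy-N-methylpropanamide
Conditions: AlMe3, CH2Cl2, 0 °C → rt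
Reagents that add atoms: N,O-dimethylhydroxylamine hydrochloride (9), CNOC.Cl
Why: Weinreb aminolysis through Me2Al–N(OMe)Me is non-basic, so C8'' is not epimerised and the aryl bromide is untouched.

**Step 5**
Reactants: 10, (2R)-2-(4-bromo-2-methoxyphenoxy)-N-methoxy-N-methylpropanamide; 5, 4-[(1E)-2,3-dimethylbuta-1,3-dien-1-yl]-2-methoxyphenyl pivalate (1.3 equiv)
Product: 11, (2R)-N-methoxy-2-{2-methoxy-4-[(1E,3E)-4-(3-methoxy-4-pivaloyloxyphenyl)-2,3-dimethylbuta-1,3-dien-1-yl]phenoxy}-N-methylpropanamide
Conditions: Pd2(dba)3 (2.5 mol %), P(t-Bu)3·HBF4 (6 mol %), Cy2NMe, dioxane, 80 °C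
Reagents that add atoms: diene 5, COc1cc(/C=C(C)/C(C)=C)ccc1OC(=O)C(C)(C)C
Why: A second Mizoroki–Heck arylation at the remaining =CH2 (bulky electron-rich phosphine for the electron-rich ArBr); loss of the benzylic H gives the conjugated E alkene, and the tertiary amine is too weak to epimerise the α-aryloxy amide.

**Step 6**
Reactants: 11, the (1E,3E)-diene Weinreb amide
Product: 12, (2R)-N-methoxy-2-{2-methoxy-4-[(2R,3R)-4-(3-methoxy-4-pivaloyloxyphenyl)-2,3-dimethylbutyl]phenoxy}-N-methylpropanamide
Conditions: [Ir(cod)(L*)]BArF (2 mol %; L* = ThrePHOX-type phosphinite–oxazoline, antipode that gives 2R,3R), H2 (50 bar), CH2Cl2, rt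
Reagents that add atoms: none
Why: Ir–N,P asymmetric hydrogenation of unfunctionalised (E)-ArCH=C(Me)R alkenes; the twisted diene offers two pseudo-C2-related styrene units with the same local enantioface, so catalyst-controlled syn-H2 addition sets C2 and C3 as R,R, and errors end up mainly as a separable meso-type diastereomer (Horeau amplification).

**Step 7 (key step)**
Reactants: 12, the (2R,3R)-dibenzylbutane Weinreb amide
Product: 13, (2R)-N-methoxy-2-{2-methoxy-4-[(1S,2S,3R)-6-methoxy-2,3-dimethyl-7-pivaloyloxy-1,2,3,4-tetrahydronaphthalen-1-yl]phenoxy}-N-methylpropanamide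
Conditions: DDQ (1.1 equiv), HFIP–CH2Cl2 (1:3), 0 °C → rt, stopped at about 85–90 % conversion; then TfOH (5 mol %), 0 °C, 10 min
Reagents that add atoms: none
Why: Proposed new method: DDQ abstracts hydride only from the CH2 para to the alkoxy donor of ring B (ring A is deactivated by its para-pivaloyloxy group), HFIP separates the cation from DDQH− so six-ring Friedel–Crafts attack by the ring-A carbon para to OMe outruns proton loss, the acid pulse re-ionises any benzylic HFIP or DDQH ether, and closure through a chair-like transition state with aryl, C2-Me and C3-Me all equatorial sets C1 = S (1,2-trans); the closest known reaction types are DDQ/acid oxidative cyclisation of dibenzylbutyrolactone lignans to aryltetralins, DDQ cross-dehydrogenative benzylic arylation, and acid cyclisation of the corresponding benzylic alcohols, which gives the same all-trans tetralins.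

**Step 8**
Reactants: 13, the tetralin Weinreb amide; 3, 4-iodo-2-methoxyphenyl pivalate (1.8 equiv)
Product: 14, (2R)-1-(3-methoxy-4-pivaloyloxyphenyl)-2-{2-methoxy-4-[(1S,2S,3R)-6-methoxy-2,3-dimethyl-7-pivaloyloxy-1,2,3,4-tetrahydronaphthalen-1-yl]phenoxy}propan-1-one
Conditions: 3, i-PrMgCl·LiCl, THF, −20 °C; then 13, −20 → 0 °C; cold aq. NH4Cl
Reagents that add atoms: aryl iodide 3 (aryl donor), COc1cc(I)ccc1OC(=O)C(C)(C)C
Why: I/Mg exchange (turbo-Grignard) tolerates hindered aryl pivalates below 0 °C, and Weinreb ketone synthesis stops at the chelated tetrahedral adduct, so the epimerisable ketone appears only on neutral quench and C8'' is retained.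

**Step 9**
Reactants: 14, the α-aryloxy ketone bis-pivalate
Product: 15, target, (6R,7S,8S)-8-(4-{[(1S,2R)-1-hydroxy-1-(4-hydroxy-3-methoxyphenyl)propan-2-yl]oxy}-3-methoxyphenyl)-3-methoxy-6,7-dimethyl-5,6,7,8-tetrahydronaphthalen-2-ol
Conditions: LiAlH4 (6 equiv), Et2O–THF (4:1), −78 °C, then 0 °C; Rochelle salt work-up
Reagents that add atoms: none
Why: Cram-chelate reduction; Li+ bridges C=O and the α-aryloxy O (helped by the ortho-OMe), so hydride attacks from the C8''–H face to give C7'' = S (erythro, expected dr about 5:1 or better, threo isomer removed by chromatography), and on warming the same reagent cleaves both aryl pivalates when C7''–O is already an alkoxide, so no quinone methide can form.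

## Compound list
| No. | Name | SMILES | Role |
|---|---|---|---|
| 1 | 4-iodo-2-methoxyphenol | COc1cc(I)ccc1O | starting material |
| 2 | pivaloyl chloride | CC(C)(C)C(=O)Cl | starting material |
| 3 | 4-iodo-2-methoxyphenyl pivalate | COc1cc(I)ccc1OC(=O)C(C)(C)C | intermediate |
| 4 | 2,3-dimethylbuta-1,3-diene | C=C(C)C(C)=C | starting material |
| 5 | 4-[(1E)-2,3-dimethylbuta-1,3-dien-1-yl]-2-methoxyphenyl pivalate | COc1cc(/C=C(C)/C(C)=C)ccc1OC(=O)C(C)(C)C | intermediate |
| 6 | 4-bromo-2-methoxyphenol | COc1cc(Br)ccc1O | starting material |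
| 7 | ethyl (S)-lactate | CCOC(=O)[C@H](C)O | starting material |
| 8 | ethyl (2R)-2-(4-bromo-2-methoxyphenoxy)propanoate | CCOC(=O)[C@@H](C)Oc1ccc(Br)cc1OC | intermediate |
| 9 | N,O-dimethylhydroxylamine hydrochloride | CNOC.Cl | starting material |
| 10 | (2R)-2-(4-bromo-2-methoxyphenoxy)-N-methoxy-N-methylpropanamide | CON(C)C(=O)[C@@H](C)Oc1ccc(Br)cc1OC | intermediate |
| 11 | (2R, 1E,3E)-diaryl-2,3-dimethylbutadiene Weinreb amide | CON(C)C(=O)[C@@H](C)Oc1ccc(/C=C(C)/C(C)=C/c2ccc(OC(=O)C(C)(C)C)c(OC)c2)cc1OC | intermediate |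
| 12 | (2R; 2R,3R)-dibenzylbutane Weinreb amide | CON(C)C(=O)[C@@H](C)Oc1ccc(C[C@@H](C)[C@H](C)Cc2ccc(OC(=O)C(C)(C)C)c(OC)c2)cc1OC | intermediate |
| 13 | (2R; 1S,2S,3R)-aryltetralin Weinreb amide, 7-O-pivalate | CON(C)C(=O)[C@@H](C)Oc1ccc([C@H]2c3cc(OC(=O)C(C)(C)C)c(OC)cc3C[C@@H](C)[C@@H]2C)cc1OC | intermediate |
| 14 | (2R; 1S,2S,3R)-α-aryloxy ketone, bis-pivalate | COc1cc(C(=O)[C@@H](C)Oc2ccc([C@H]3c4cc(OC(=O)C(C)(C)C)c(OC)cc4C[C@@H](C)[C@@H]3C)cc2OC)ccc1OC(=O)C(C)(C)C | intermediate |
| 15 | CID53359464 | COc1cc([C@H](O)[C@@H](C)Oc2ccc([C@H]3c4cc(O)c(OC)cc4C[C@@H](C)[C@@H]3C)cc2OC)ccc1O | target |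

## Summary
**Total steps:** 9.
**Longest linear sequence:** 7 (steps 1, 2, 5–9, or equally steps 3–9).

**Three steps most likely to fail**

1. **Step 7 (oxidative C–H cyclisation).**
   - Risks: proton loss to the styrene, which erodes C2; over-oxidation of the doubly benzylic C1–H of 13, which is the most likely limit on yield; and aryl–aryl coupling.
   - Fallback: switch to a quinone-methide closure. Use TBS-protected 4-bromoguaiacol in Step 5, hydrogenate and desilylate. Oxidise the free ring-B phenol with Ag2O to the p-quinone methide and close with catalytic acid to 7-O-pivaloylguaiacin. Then install the lactate by Mitsunobu reaction and continue with Steps 4, 8 and 9.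
2. **Step 6 (double asymmetric hydrogenation).**
   - Risks: 1,4-addition or isomerisation to the tetrasubstituted alkene, and a mismatched second reduction giving the meso-type isomer.
   - Fallback: build the C2–C3 bond with an auxiliary. Oxidatively homocouple the enolate of commercial 4-benzyl-3-propionyloxazolidin-2-one and reduce to (2S,3S)-2,3-dimethylbutane-1,4-diol (same spatial arrangement as 2R,3R in 12). Form the cyclic sulfate and carry out two successive Cu-catalysed aryl-Grignard couplings, with ring B carried as a protected phenol and the lactate added afterwards.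
3. **Step 5 (second Heck on the hindered diene).**
   - Risks: cross-conjugated β-H elimination isomers and low conversion.
   - Fallback: Suzuki–Miyaura diene assembly. Couple each aryl halide with propyne (Sonogashira) and apply Cu-catalysed syn-hydroboration to give the ArCH=C(Me)Bpin units. Convert one of them to the alkenyl iodide and cross-couple, so both E geometries come from syn-hydrometalation.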